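Ring A is closed by the C3–C4 bond through an intramolecular ketene–aldehyde [2+2] cycloaddition. The step exploits the cis 1,3-dioxygen array O3–C3–C4–C24–O of ring A: a temporary β-lactone joins O3 to C24 while C3–C4 forms, so the C3 carbinol and the quaternary C4 (oxygenated carbon axial, syn to the C10 methyl) arise in one operation. The precursor is a 3,4-seco-drimane: ring B, made from (S)-carvone, carries a CH2CH2CHO arm on C10 and a methylketene arm on C5, with the exocyclic methylene still masked as a tetrasubstituted enoate. Deconjugation, lactone reduction, etherification at C11 and acetylation at C24 finish the target.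

Key step: step 9

Remark (assumptions): positions are cited in drimane numbering, also for the monocyclic intermediates (ring A: C1–C5 and C10; ring B: C5–C10; C11 on C9; C12 on C8; C24 is the oxygenated carbon on C4). LiN(i-Pr)2 and LiBH(s-Bu)3 are taken as commercial solutions.

Step 1
Reactants: 1 (S)-(+)-carvone
Product: 3 α′-methylcarvone (epimer mixture at the methylated carbon, the future C10), via lithium dienolate of carvone 2 (not isolated)
Conditions: LiN(i-Pr)2, THF, −78 °C; MeI, −78 → 0 °C
Reagents that add atoms: iodomethane, CI
Why: Kinetic α′-deprotonation of the enone gives the cross-conjugated dienolate, which is C-methylated (enolate alkylation); the new centre forms as an epimer mixture that is erased by re-enolisation in step 2.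

Step 2
Reactants: 3 α′-methylcarvone
Product: 5 α′-allyl-α′-methylcarvone (allyl trans to isopropenyl, methyl cis), via lithium enolate of methylcarvone 4 (not isolated)
Conditions: LiN(i-Pr)2, THF, −78 °C; allyl bromide, DMPU, −78 → 0 °C
Reagents that add atoms: allyl bromide, C=CCBr
Why: A second kinetic enolisation gives the tetrasubstituted enolate and allyl bromide should attack the face anti to the neighbouring isopropenyl group (enolate alkylation under 1,2-substrate control), setting quaternary C10 with the C1–C3 arm trans to the C5 substituent.

Step 3
Reactants: 5 α′-allyl-α′-methylcarvone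
Product: 6 isopropenyl epoxide of 5 (epimers at the oxirane carbon)
Conditions: mCPBA, CH2Cl2, 0 °C
Reagents that add atoms: 3-chloroperbenzoic acid, OOC(=O)c1cccc(Cl)c1
Why: Prilezhaev epoxidation should pick the electron-rich 1,1-disubstituted alkene over the monosubstituted allyl alkene and the electron-poor enone; the oxirane carbon (future C4) is an inconsequential epimer mixture because it becomes planar in step 9.

Step 4
Reactants: 6 isopropenyl epoxide
Product: 8 tetrasubstituted enol triflate (C9–OTf, C8=C9), via lithium enolate of the reduced enone 7 (not isolated)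
Conditions: LiBH(s-Bu)3, THF, −78 °C; PhNTf2, −78 °C → rt
Reagents that add atoms: N-phenylbis(trifluoromethanesulfonimide), O=S(=O)(N(c1ccccc1)S(=O)(=O)C(F)(F)F)C(F)(F)F
Why: The bulky borohydride delivers hydride 1,4 to the β-unsubstituted, carbonyl-hindered enone (conjugate reduction) and the regiodefined enolate is O-sulfonylated; the oxirane should be inert at −78 °C and no stereocentre is created.

Step 5
Reactants: 8 enol triflate
Product: 9 methyl ester (C11 as CO2Me on C9, C8=C9, epoxide retained)
Conditions: Pd(OAc)2 (cat.), dppp, CO (1 atm), MeOH, Et3N, DMF, 70 °C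
Reagents that add atoms: carbon monoxide, [C-]#[O+]; methanol, CO
Why: Oxidative addition of zerovalent palladium into the C–OTf bond, CO insertion and methanolysis (alkoxycarbonylation of an enol triflate) install C11 at the ester oxidation level.

Step 6
Reactants: 9 epoxy ester
Product: 10 α-branched aldehyde (C24 as CHO, epimers at C4)
Conditions: BF3·OEt2 (cat.), CH2Cl2, −78 °C
Reagents that add atoms: none
Why: Meinwald rearrangement: Lewis-acid opening of the 2,2-disubstituted oxirane at the tertiary carbon and a 1,2-hydride shift give the aldehyde, the enoate alkene being too electron-poor to intercept the cation.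

Step 7
Reactants: 10 aldehyde
Product: 11 carboxylic acid (C24 as CO2H)
Conditions: NaClO2, NaH2PO4, 2-methyl-2-butene, t-BuOH/H2O, rt
Reagents that add atoms: sodium chlorite, [Na+].[O-]Cl=O
Why: Pinnick oxidation converts the hindered aldehyde into the acid without touching the alkenes, hypochlorous acid being scavenged by 2-methyl-2-butene.

Step 8
Reactants: 11 acid
Product: 12 seco aldehyde acid (C3 as CHO on the C10 arm)
Conditions: PdCl2(PhCN)2, CuCl2·2H2O, AgNO2 (all cat.), O2 (1 atm), t-BuOH/MeNO2, rt
Reagents that add atoms: dioxygen, O=O
Why: Aldehyde-selective Wacker oxidation (divalent palladium with a nitrite co-catalyst) should deliver oxygen to the terminal carbon of the monosubstituted alkene, helped by the adjacent quaternary carbon, while the tetrasubstituted enoate is inert.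

Step 9
Reactants: 12 seco aldehyde acid
Product: 15 tricyclic β-lactone (ring A closed; oxetan-2-one fused at C3–C4), via acid chloride 13 (not isolated), via dialkylketene 14 (not isolated)
Conditions: 1-chloro-N,N,2-trimethylprop-1-en-1-amine, CH2Cl2, 0 °C; then Et3N, toluene, 80 °C, slow addition (high dilution)
Reagents that add atoms: none
Why: Triethylamine dehydrochlorinates the α-branched acid chloride to the dialkylketene, whose nucleophilic terminal carbon C4 bonds to the aldehyde carbon C3 while the aldehyde oxygen bonds to the ketene carbonyl carbon C24 in a thermal intramolecular ketene–carbonyl [2+2] cycloaddition. The closest known reaction type is the β-lactone synthesis from ketenes and aldehydes, including its intramolecular thermal variant from acid chlorides and tertiary amines. Ring A closes in the 6-exo-trig mode (C4 onto C3=O) through a chair in which both arms are equatorial on ring B, and the oxetan-2-one closes with it as a four-membered ring that can only be cis-fused. The cis fusion ties the configuration of C3 to that of C4, and C4 is set by the angular C10 methyl: the slim sp-hybridised ketene carbon should take the axial site syn to that methyl so that the C4 methyl avoids a methyl/methyl 1,3-diaxial contact, which places O3 equatorial. The step needs capture of the ketene by the aldehyde faster than dimerisation, which slow addition and the six-membered tether should secure, and it needs no competing ketenophile, which is why the exocyclic methylene is still masked as the electron-poor enoate.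

Step 10
Reactants: 15 tricyclic β-lactone
Product: 17 β-lactone with 8(12)-exocyclic methylene (9-H anti to the C10 methyl, CO2Me equatorial), via lithium dienolate 16 (not isolated)
Conditions: LiN(i-Pr)2, THF/DMPU, −78 °C; AcOH, −78 °C
Reagents that add atoms: none
Why: Deconjugative isomerisation of an α,β-unsaturated ester: the base removes a proton from the C12 methyl, which is syn to the ester, and kinetic α-protonation at C9 should occur axially on the face anti to the axial C10 methyl; the hindered β-lactone has no α-hydrogen and should survive at −78 °C.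

Step 11
Reactants: 17 exocyclic-methylene β-lactone ester
Product: 18 (3R,4R,5S,9R,10R)-drim-8(12)-ene-3,11,24-triol
Conditions: LiAlH4, THF, 0 °C → rt
Reagents that add atoms: none
Why: Hydride reduction cleaves the β-lactone at the acyl–oxygen bond (C3 configuration retained) and reduces the methyl ester, unveiling all three hydroxyls in one operation.

Step 12
Reactants: 18 triol; 19 umbelliferone (7-hydroxycoumarin)
Product: 20 C11 umbelliferyl ether diol
Conditions: PPh3, DIAD, THF, 0 °C → rt
Reagents that add atoms: none
Why: Mitsunobu etherification with the acidic phenol should occur only at C11, the one hydroxyl-bearing carbon open to SN2 displacement (C24 is neopentyl, C3 is secondary next to quaternary C4); no stereocentre is affected.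

Step 13
Reactants: 20 ether diol
Product: 21 target CNP0271943.1
Conditions: Ac2O, pyridine, CH2Cl2, −20 → 0 °C
Reagents that add atoms: acetic anhydride, CC(=O)OC(C)=O
Why: Acylation should discriminate the primary C24 hydroxyl from the secondary C3 hydroxyl flanked by quaternary C4 (selective esterification of the primary alcohol of a 1,3-diol).

Compound list
1 | (S)-(+)-carvone, (5S)-2-methyl-5-(prop-1-en-2-yl)cyclohex-2-en-1-one | CC1=CC[C@H](C(C)=C)CC1=O | starting material
2 | lithium cross-conjugated dienolate of carvone | CC1=CC[C@H](C(C)=C)C=C1O[Li] | intermediate (not isolated)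
3 | α′-methylcarvone, (5S)-2,6-dimethyl-5-(prop-1-en-2-yl)cyclohex-2-en-1-one, epimers at the methylated carbon | CC1=CC[C@H](C(C)=C)C(C)C1=O | intermediate
4 | lithium enolate of methylcarvone (tetrasubstituted) | CC1=CC[C@H](C(C)=C)C(C)=C1O[Li] | intermediate (not isolated)
5 | (5R,6R)-2,6-dimethyl-6-(prop-2-en-1-yl)-5-(prop-1-en-2-yl)cyclohex-2-en-1-one (allyl trans to isopropenyl) | CC1=CC[C@H](C(C)=C)[C@](CC=C)(C)C1=O | intermediate
6 | 6-allyl-2,6-dimethyl-5-(2-methyloxiran-2-yl)cyclohex-2-en-1-one (ring stereocentres as in 5, oxirane carbon epimeric) | CC1=CC[C@H](C2(C)CO2)[C@](CC=C)(C)C1=O | intermediate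
7 | lithium enolate from conjugate reduction of 6 | CC=1CC[C@H](C2(C)CO2)[C@](CC=C)(C)C=1O[Li] | intermediate (not isolated)
8 | 6-allyl-2,6-dimethyl-5-(2-methyloxiran-2-yl)cyclohex-1-en-1-yl trifluoromethanesulfonate | CC=1CC[C@H](C2(C)CO2)[C@](CC=C)(C)C=1OS(=O)(=O)C(F)(F)F | intermediate
9 | methyl 6-allyl-2,6-dimethyl-5-(2-methyloxiran-2-yl)cyclohex-1-ene-1-carboxylate | CC=1CC[C@H](C2(C)CO2)[C@](CC=C)(C)C=1C(=O)OC | intermediate
10 | methyl 6-allyl-2,6-dimethyl-5-(1-oxopropan-2-yl)cyclohex-1-ene-1-carboxylate (side-chain α-carbon epimeric) | CC=1CC[C@H](C(C)C=O)[C@](CC=C)(C)C=1C(=O)OC | intermediate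
11 | 2-[2-allyl-3-(methoxycarbonyl)-2,4-dimethylcyclohex-3-en-1-yl]propanoic acid | CC=1CC[C@H](C(C)C(O)=O)[C@](CC=C)(C)C=1C(=O)OC | intermediate
12 | 2-[3-(methoxycarbonyl)-2,4-dimethyl-2-(3-oxopropyl)cyclohex-3-en-1-yl]propanoic acid (3,4-seco-drimane aldehyde acid) | CC=1CC[C@H](C(C)C(O)=O)[C@](CCC=O)(C)C=1C(=O)OC | intermediate
13 | acid chloride of 12 | CC=1CC[C@H](C(C)C(Cl)=O)[C@](CCC=O)(C)C=1C(=O)OC | intermediate (not isolated)
14 | dialkylketene, methyl 2,6-dimethyl-5-(1-oxoprop-1-en-2-yl)-6-(3-oxopropyl)cyclohex-1-ene-1-carboxylate | CC=1CC[C@H](C(C)=C=O)[C@](CCC=O)(C)C=1C(=O)OC | intermediate (not isolated)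
15 | methyl drim-8-en-11-oate carrying an oxetan-2-one fused at C3–C4 (ring O on C3, C=O carbon C24 on C4; trans-decalin; lactone cis-fused, C24 axial and syn to the C10 methyl, C4 methyl and O3 equatorial) | CC=1CC[C@@H]2[C@]3(C)C(=O)O[C@@H]3CC[C@@]2(C)C=1C(=O)OC | intermediate
16 | lithium dienolate of 15 (C9=C11 enolate, C8=C12) | C=C1CC[C@@H]2[C@]3(C)C(=O)O[C@@H]3CC[C@@]2(C)C1=C(OC)O[Li] | intermediate (not isolated)
17 | the same β-lactone with 8(12)-exocyclic methylene, 9-H anti to the C10 methyl, CO2Me equatorial | C=C1CC[C@@H]2[C@]3(C)C(=O)O[C@@H]3CC[C@@]2(C)[C@@H]1C(=O)OC | intermediate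
18 | (3R,4R,5S,9R,10R)-drim-8(12)-ene-3,11,24-triol (3-OH equatorial, 24-CH2OH axial and syn to the C10 methyl) | C=C1CC[C@@H]2[C@](C)(CO)[C@H](O)CC[C@@]2(C)[C@@H]1CO | intermediate
19 | umbelliferone, 7-hydroxy-2H-chromen-2-one | Oc1ccc2ccc(=O)oc2c1 | starting material
20 | 7-{[(3R,4R,5S,9R,10R)-3,24-dihydroxydrim-8(12)-en-11-yl]oxy}-2H-chromen-2-one | C=C1CC[C@@H]2[C@](C)(CO)[C@H](O)CC[C@@]2(C)[C@@H]1COc1ccc2ccc(=O)oc2c1 | intermediate
21 | 7-{[(3R,4R,5S,9R,10R)-24-acetoxy-3-hydroxydrim-8(12)-en-11-yl]oxy}-2H-chromen-2-one (CNP0271943.1) | C=C1CC[C@@H]2[C@](C)(COC(C)=O)[C@H](O)CC[C@@]2(C)[C@@H]1COc1ccc2ccc(=O)oc2c1 | target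

Total step count: 13. Longest linear sequence: 13 steps (from 1; umbelliferone 19 enters at step 12).

Steps most likely to fail

1. Step 9 (ring closure). The unactivated aldehyde may capture the dialkylketene too slowly, so that dimerisation or hydrolysis of the ketene takes over, or closure through a boat may erode the C3/C4 selectivity.

2. Step 10 (deconjugation). Deprotonation may compete at C7 and give the endocyclic isomer, the dienolate may be reprotonated at C12, or the amide base may attack the strained lactone. The fallback sets out from 15 and comes back at 17 without a new compound. It is a photochemical deconjugation (254 nm, Et2O, catalytic 1,2-dimethylimidazole): photoenolisation by a 1,5-hydrogen shift can only take a hydrogen from the C12 methyl syn to the ester, and ketonisation of the dienol gives 17 without strong base.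

3. Step 12 (etherification). Displacement at the β-branched C11 may be slow, so that elimination toward the diene or alkylation of the hydrazide by-product competes. The fallback sets out from 18 and comes back at 20. Selective sulfonylation of the least hindered primary hydroxyl (TsCl, pyridine, 0 °C) should give the 11-tosylate F1, which is displaced by the caesium salt of 19 (Cs2CO3, DMF, 70 °C). These conditions can be forced in a way the Mitsunobu reaction cannot.

Further compounds
F0 | step 10 | none | none
F1 | step 12 | 3,24-dihydroxydrim-8(12)-en-11-yl 4-methylbenzenesulfonate | C=C1CC[C@@H]2[C@](C)(CO)[C@H](O)CC[C@@]2(C)[C@@H]1COS(=O)(=O)c1ccc(C)cc1
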